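Ring atoms are numbered C1 (quaternary, CH3 and CH=CHBr), C2 (CHBr), C3 (CH2), C4 (CHCl), C5 (CCl, CH3) and C6 (CH2). The alkenyl group on C1 is read as two carbons of a former allyl electrophile and the heteroatom-bearing C2 as a former carbanion, so the ring is opened at C1–C2. One palladium-catalysed ring-closing Tsuji–Trost alkylation by an α-boryl carbanion then makes this bond, closes the carbocycle, sets C1 and C2, and leaves boron on C2 and silicon on the alkenyl arm as bromine precursors. Its substrate is an acyclic (R)-1-silyl allyl tert-butyl carbonate with an (E)-trisubstituted alkene, linked through a (Z)-trisubstituted alkene to a geminal bis(pinacolboronate).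

Key step: step 12

Assumption: the ring closure is taken to follow the usual course of stabilised nucleophiles (carbonate leaves anti to palladium, carbon attacks anti to palladium), which makes the (R)-carbinol the required precursor; an inner-sphere course would call for the (S)-carbinol, available with the mirror-image ligand in step 7.

Design remarks (ring positions C1–C6 as defined above are used throughout):
- The carbinol carbon is made as a single enantiomer. Ionisation is stereospecific, and a 1-silyl-3,3-dialkyl π-allyl can change faces only through an anti-silyl complex, so a racemic carbonate would not funnel into one complex. C1 is therefore set by chirality transfer and an achiral ligand suffices.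
- The leaving group is a tert-butyl carbonate. It releases tert-butoxide, the usual activator of geminal bis(boronates), and it resists the carbanion used in step 11.
- The geminal bis(boronate) enters last before the key step, because it tolerates neither trimethylaluminium nor copper alkoxides.
- The ring alkene is dichlorinated through its epoxide by two inversions, because a trisubstituted alkene is a poor substrate for direct catalytic syn-dichlorination.
- The vinylsilane is brominated last, when no other alkene remains.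

Step 1
Reactants: 1 (tert-butyldimethylsilyloxy)acetaldehyde; 2 ethyl 2-[bis(2,2,2-trifluoroethoxy)phosphoryl]propanoate
Product: 3 ethyl (Z)-4-[(tert-butyldimethylsilyl)oxy]-2-methylbut-2-enoate
Conditions: KHMDS, 18-crown-6, THF, −78 °C
Reagents that add atoms: none
Why: Still–Gennari olefination, in which the electron-poor phosphonate eliminates from the kinetic adduct and should give the (Z)-trisubstituted enoate, placing the ester carbon and the silyloxymethyl group cis as the later ring alkene requires.

Step 2
Reactants: 3 ethyl (Z)-4-[(tert-butyldimethylsilyl)oxy]-2-methylbut-2-enoate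
Product: 4 (Z)-4-[(tert-butyldimethylsilyl)oxy]-2-methylbut-2-en-1-ol
Conditions: DIBAL-H (2.2 equiv), CH2Cl2, −78 °C; Rochelle salt
Reagents that add atoms: none
Why: DIBAL-H 1,2-reduction of an α,β-unsaturated ester to the allylic alcohol, which leaves the alkene geometry and the silyl ether untouched and delivers the two allylic termini differentiated.

Step 3
Reactants: 4 (Z)-4-[(tert-butyldimethylsilyl)oxy]-2-methylbut-2-en-1-ol
Product: 5 (Z)-[(4-bromo-3-methylbut-2-en-1-yl)oxy](tert-butyl)dimethylsilane
Conditions: CBr4, PPh3, CH2Cl2, 0 °C; used at once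
Reagents that add atoms: carbon tetrabromide, BrC(Br)(Br)Br
Why: Appel bromination of a primary allylic alcohol under neutral conditions, a direct SN2 displacement that should cause neither allylic transposition nor Z/E isomerisation.

Step 4
Reactants: 5 (Z)-[(4-bromo-3-methylbut-2-en-1-yl)oxy](tert-butyl)dimethylsilane; 6 ethynylmagnesium bromide
Product: 7 (Z)-tert-butyldimethyl[(3-methylhex-2-en-5-yn-1-yl)oxy]silane
Conditions: 6 (3 equiv), CuBr·SMe2 (10 mol %), THF, 0 °C → rt
Reagents that add atoms: none
Why: Copper-catalysed coupling of an alkynyl Grignard reagent with a primary allylic bromide, which should occur at the halide-bearing carbon with the (Z)-alkene intact and give the skipped enyne, the excess of 6 suppressing double allylation.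

Step 5
Reactants: 7 (Z)-tert-butyldimethyl[(3-methylhex-2-en-5-yn-1-yl)oxy]silane
Product: 9 (2E,5Z)-7-[(tert-butyldimethylsilyl)oxy]-3,5-dimethylhepta-2,5-dien-1-ol, via alkenyldimethylalane 8 (not isolated)
Conditions: Me3Al (3 equiv), Cp2ZrCl2 (0.25 equiv), CH2Cl2, 0 °C → rt; volatiles removed; then n-BuLi, THF, (CH2O)n, −78 °C → rt
Reagents that add atoms: trimethylaluminium, C[Al](C)C; paraformaldehyde (as formaldehyde), C=O
Why: Negishi zirconium-catalysed methylalumination adds CH3 and Al syn across the terminal alkyne with aluminium at the terminus, which fixes the (E)-trisubstituted alkene, and the alkenylalanate formed with n-BuLi is hydroxymethylated by formaldehyde with retention of geometry.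

Step 6
Reactants: 9 (2E,5Z)-7-[(tert-butyldimethylsilyl)oxy]-3,5-dimethylhepta-2,5-dien-1-ol
Product: 10 (2E,5Z)-7-[(tert-butyldimethylsilyl)oxy]-3,5-dimethylhepta-2,5-dienal
Conditions: activated MnO2 (excess), CH2Cl2, rt
Reagents that add atoms: none
Why: MnO2 oxidation of a primary allylic alcohol, a neutral heterogeneous oxidation that should leave the (E)-enal and the skipped diene unisomerised.

Step 7
Reactants: 10 (2E,5Z)-7-[(tert-butyldimethylsilyl)oxy]-3,5-dimethylhepta-2,5-dienal; 11 2-[dimethyl(phenyl)silyl]-4,4,5,5-tetramethyl-1,3,2-dioxaborolane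
Product: 13 (1R,2E,5Z)-7-[(tert-butyldimethylsilyl)oxy]-1-[dimethyl(phenyl)silyl]-3,5-dimethylhepta-2,5-dien-1-ol, via O-pinacolboryl ether 12 (not isolated)
Conditions: CuF(PPh3)3·2MeOH (5 mol %), DTBM-SEGPHOS (6 mol %; the enantiomer that delivers the (R)-carbinol, to be assigned on the first run), toluene, 0 °C; then aq. NH4Cl
Reagents that add atoms: none
Why: Copper-catalysed enantioselective 1,2-addition of a silyl nucleophile from a Si–B reagent to an aldehyde, in which the chiral bisphosphine–copper–silyl species selects the aldehyde face and so sets the (R)-carbinol, β,β-disubstitution disfavours conjugate addition, and O-borylation of the copper alkoxide forestalls Brook rearrangement.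

Step 8
Reactants: 13 (1R,2E,5Z)-7-[(tert-butyldimethylsilyl)oxy]-1-[dimethyl(phenyl)silyl]-3,5-dimethylhepta-2,5-dien-1-ol
Product: 14 tert-butyl (1R,2E,5Z)-7-[(tert-butyldimethylsilyl)oxy]-1-[dimethyl(phenyl)silyl]-3,5-dimethylhepta-2,5-dien-1-yl carbonate
Conditions: Boc2O (1.5 equiv), DMAP (0.2 equiv), MeCN, rt
Reagents that add atoms: di-tert-butyl dicarbonate, CC(C)(C)OC(=O)OC(=O)OC(C)(C)C
Why: DMAP-catalysed O-acylation to the mixed carbonate, which needs no metal alkoxide, so the α-silyl carbinol cannot undergo Brook rearrangement and its stereocentre is not touched.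

Step 9
Reactants: 14 tert-butyl (1R,2E,5Z)-7-[(tert-butyldimethylsilyl)oxy]-1-[dimethyl(phenyl)silyl]-3,5-dimethylhepta-2,5-dien-1-yl carbonate
Product: 15 tert-butyl (1R,2E,5Z)-1-[dimethyl(phenyl)silyl]-7-hydroxy-3,5-dimethylhepta-2,5-dien-1-yl carbonate
Conditions: PPTS (0.2 equiv), MeOH, rt
Reagents that add atoms: none
Why: Mild acid-catalysed methanolysis of a primary allylic TBS ether, which should spare the tert-butyl carbonate and the allylic C–Si bond that a fluoride source would endanger.

Step 10
Reactants: 15 tert-butyl (1R,2E,5Z)-1-[dimethyl(phenyl)silyl]-7-hydroxy-3,5-dimethylhepta-2,5-dien-1-yl carbonate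
Product: 16 tert-butyl (1R,2E,5Z)-7-bromo-1-[dimethyl(phenyl)silyl]-3,5-dimethylhepta-2,5-dien-1-yl carbonate
Conditions: CBr4, PPh3, CH2Cl2, −20 → 0 °C; used at once
Reagents that add atoms: carbon tetrabromide, BrC(Br)(Br)Br
Why: Appel bromination of the primary allylic alcohol, neutral conditions that are compatible with the allylic carbonate and the allylsilane unit.

Step 11
Reactants: 16 tert-butyl (1R,2E,5Z)-7-bromo-1-[dimethyl(phenyl)silyl]-3,5-dimethylhepta-2,5-dien-1-yl carbonate; 17 bis(pinacolboryl)methane
Product: 19 tert-butyl (1R,2E,5Z)-1-[dimethyl(phenyl)silyl]-3,5-dimethyl-8,8-bis(4,4,5,5-tetramethyl-1,3,2-dioxaborolan-2-yl)octa-2,5-dien-1-yl carbonate, via lithiobis(pinacolboryl)methane 18 (not isolated)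
Conditions: 17 (1.3 equiv), LiTMP (1.2 equiv, from TMP and n-BuLi), THF, 0 °C; then 16, −78 → 0 °C
Reagents that add atoms: none
Why: SN2 alkylation of a lithiated geminal bis(boronate) (a boron-stabilised carbanion) with a primary allylic bromide, which should be much faster than attack on the hindered tert-butyl carbonate.

Step 12
Reactants: 19 tert-butyl (1R,2E,5Z)-1-[dimethyl(phenyl)silyl]-3,5-dimethyl-8,8-bis(4,4,5,5-tetramethyl-1,3,2-dioxaborolan-2-yl)octa-2,5-dien-1-yl carbonate
Product: 20 2-{(1R,6R)-6-[(E)-2-(dimethylphenylsilyl)ethenyl]-4,6-dimethylcyclohex-3-en-1-yl}-4,4,5,5-tetramethyl-1,3,2-dioxaborolane (boron trans to the alkenyl arm)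
Conditions: Pd2(dba)3·CHCl3 (2.5 mol %), dppe (6 mol %), THF (0.02 M), 25 → 45 °C, no added base
Reagents that add atoms: none
Why: Proposed new method: Pd(0) ionises the allylic tert-butyl carbonate anti to the leaving group to a 1-silyl-3,3-dialkyl π-allyl complex (silyl syn), CO2 is lost, and the released tert-butoxide adds to one boron of the geminal bis(boronate) to give a borate whose C–B bond acts as an α-boryl carbanion and attacks the allyl terminus anti to palladium. The closest known reaction types are palladium- and iridium-catalysed allylic substitutions with α-boryl carbanions generated from geminal bis(boronates), and alkoxide-promoted deborylative cyclisations of geminal bis(boronates) onto tethered electrophiles; the ring-closing, quaternary-carbon-forming combination is the extension proposed here. The cyclohexene closes by 6-exo attack on the π-allyl, which forms the C1–C2 bond. C1 is set by chirality transfer from the (R)-carbinol, because ionisation and C–C bond formation both take place anti to palladium and the unsymmetrical π-allyl cannot change faces without placing silicon anti; C2 is expected to follow from a chair-like transition state with the retained Bpin group and the allylpalladium arm both pseudo-equatorial, which puts boron trans to the alkenyl arm. The step needs attack at the fully substituted allyl terminus, secured by the distal-directing silyl group and by the six- over eight-membered ring preference, and it needs an (E)-vinylsilane, secured by the syn position of silicon.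

Step 13
Reactants: 20 2-{(1R,6R)-6-[(E)-2-(dimethylphenylsilyl)ethenyl]-4,6-dimethylcyclohex-3-en-1-yl}-4,4,5,5-tetramethyl-1,3,2-dioxaborolane
Product: 22 {(E)-2-[(1S,6S)-6-bromo-1,3-dimethylcyclohex-3-en-1-yl]ethenyl}dimethyl(phenyl)silane, via lithium arylboronate complex 21 (not isolated)
Conditions: 3,5-(CF3)2C6H3Li (from the aryl bromide and n-BuLi), THF, −78 °C; then NBS, THF/MeCN, −78 °C; Na2S2O3 quench
Reagents that add atoms: N-bromosuccinimide, O=C1CCC(=O)N1Br
Why: Stereospecific bromodeboronation of a secondary boronic ester through its electron-poor aryl boronate complex, an SE2 reaction with inversion at carbon that turns the trans C–B bond into a C–Br bond cis to the alkenyl arm, the borate reacting with NBS at −78 °C far faster than either alkene should.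

Step 14
Reactants: 22 {(E)-2-[(1S,6S)-6-bromo-1,3-dimethylcyclohex-3-en-1-yl]ethenyl}dimethyl(phenyl)silane
Product: 23 {(E)-2-[(1R,3S,4S,6S)-4-bromo-1,3-dimethyl-7-oxabicyclo[4.1.0]heptan-3-yl]ethenyl}dimethyl(phenyl)silane (epoxide oxygen cis to the C1 methyl, trans to Br and the alkenyl arm)
Conditions: mCPBA (1.1 equiv), NaHCO3, CH2Cl2, 0 °C
Reagents that add atoms: 3-chloroperoxybenzoic acid, O=C(OO)c1cccc(Cl)c1
Why: Prilezhaev epoxidation of the trisubstituted ring alkene, which is far more nucleophilic than the hindered vinylsilane, with the peracid expected on the face anti to the cis-disposed bromine and alkenyl arm because in either half-chair one of these two groups is axial on their own face.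

Step 15
Reactants: 23 {(E)-2-[(1R,3S,4S,6S)-4-bromo-1,3-dimethyl-7-oxabicyclo[4.1.0]heptan-3-yl]ethenyl}dimethyl(phenyl)silane
Product: 24 (1S,2S,4S,5S)-5-bromo-2-chloro-4-{(E)-2-[dimethyl(phenyl)silyl]ethenyl}-2,4-dimethylcyclohexan-1-ol (tertiary Cl at C5 cis to Br, C4–OH trans to that Cl)
Conditions: HCl (2 M in Et2O, 1.5 equiv), CH2Cl2, −40 °C
Reagents that add atoms: hydrogen chloride, Cl
Why: Acid-mediated Markovnikov ring opening of a trisubstituted epoxide, in which chloride attacks the tertiary carbon C5 with inversion, anti to the oxygen, and so places the tertiary chloride on the face of bromine and leaves a trans secondary alcohol at C4.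

Step 16
Reactants: 24 (1S,2S,4S,5S)-5-bromo-2-chloro-4-{(E)-2-[dimethyl(phenyl)silyl]ethenyl}-2,4-dimethylcyclohexan-1-ol
Product: 25 {(E)-2-[(1S,2S,4R,5S)-2-bromo-4,5-dichloro-1,5-dimethylcyclohexyl]ethenyl}dimethyl(phenyl)silane
Conditions: PPh3 (3 equiv), CCl4, 70 °C
Reagents that add atoms: carbon tetrachloride, ClC(Cl)(Cl)Cl
Why: Appel deoxychlorination, in which chloride displaces the alkoxyphosphonium group at C4 by SN2 in a non-polar medium, inverting C4 and making the two chlorines cis.

Step 17
Reactants: 25 {(E)-2-[(1S,2S,4R,5S)-2-bromo-4,5-dichloro-1,5-dimethylcyclohexyl]ethenyl}dimethyl(phenyl)silane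
Product: 26 (1S,2S,4R,5S)-2-bromo-1-[(E)-2-bromoethenyl]-4,5-dichloro-1,5-dimethylcyclohexane (target)
Conditions: NBS (1.2 equiv), MeCN, 0 °C → rt, dark
Reagents that add atoms: N-bromosuccinimide, O=C1CCC(=O)N1Br
Why: Electrophilic ipso-bromodesilylation of the (E)-vinylsilane in a polar, non-nucleophilic solvent, where the β-silyl cation loses silicon faster than bromide can add, so the (E) geometry is retained, and no other alkene is left to compete.

Compound list
1 | (tert-butyldimethylsilyloxy)acetaldehyde | O=CCO[Si](C)(C)C(C)(C)C | starting material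
2 | ethyl 2-[bis(2,2,2-trifluoroethoxy)phosphoryl]propanoate | CCOC(=O)C(C)P(=O)(OCC(F)(F)F)OCC(F)(F)F | starting material
3 | ethyl (Z)-4-[(tert-butyldimethylsilyl)oxy]-2-methylbut-2-enoate | CCOC(=O)/C(C)=C\CO[Si](C)(C)C(C)(C)C | intermediate
4 | (Z)-4-[(tert-butyldimethylsilyl)oxy]-2-methylbut-2-en-1-ol | OC/C(C)=C\CO[Si](C)(C)C(C)(C)C | intermediate
5 | (Z)-[(4-bromo-3-methylbut-2-en-1-yl)oxy](tert-butyl)dimethylsilane | BrC/C(C)=C\CO[Si](C)(C)C(C)(C)C | intermediate
6 | ethynylmagnesium bromide | C#C[Mg]Br | starting material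
7 | (Z)-tert-butyldimethyl[(3-methylhex-2-en-5-yn-1-yl)oxy]silane | C#CC/C(C)=C\CO[Si](C)(C)C(C)(C)C | intermediate
8 | [(1E,4Z)-6-[(tert-butyldimethylsilyl)oxy]-2,4-dimethylhexa-1,4-dien-1-yl]dimethylalane (not isolated) | C[Al](C)/C=C(C)/C/C(C)=C\CO[Si](C)(C)C(C)(C)C | intermediate
9 | (2E,5Z)-7-[(tert-butyldimethylsilyl)oxy]-3,5-dimethylhepta-2,5-dien-1-ol | OC/C=C(C)/C/C(C)=C\CO[Si](C)(C)C(C)(C)C | intermediate
10 | (2E,5Z)-7-[(tert-butyldimethylsilyl)oxy]-3,5-dimethylhepta-2,5-dienal | O=C/C=C(C)/C/C(C)=C\CO[Si](C)(C)C(C)(C)C | intermediate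
11 | 2-[dimethyl(phenyl)silyl]-4,4,5,5-tetramethyl-1,3,2-dioxaborolane | C[Si](C)(c1ccccc1)B1OC(C)(C)C(C)(C)O1 | starting material
12 | O-pinacolboryl ether of 13 (not isolated) | CC1(C)OB(O[C@H]([Si](C)(C)c2ccccc2)/C=C(C)/C/C(C)=C\CO[Si](C)(C)C(C)(C)C)OC1(C)C | intermediate
13 | (1R,2E,5Z)-7-[(tert-butyldimethylsilyl)oxy]-1-[dimethyl(phenyl)silyl]-3,5-dimethylhepta-2,5-dien-1-ol | O[C@H]([Si](C)(C)c1ccccc1)/C=C(C)/C/C(C)=C\CO[Si](C)(C)C(C)(C)C | intermediate
14 | tert-butyl (1R,2E,5Z)-7-[(tert-butyldimethylsilyl)oxy]-1-[dimethyl(phenyl)silyl]-3,5-dimethylhepta-2,5-dien-1-yl carbonate | CC(C)(C)OC(=O)O[C@H]([Si](C)(C)c1ccccc1)/C=C(C)/C/C(C)=C\CO[Si](C)(C)C(C)(C)C | intermediate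
15 | tert-butyl (1R,2E,5Z)-1-[dimethyl(phenyl)silyl]-7-hydroxy-3,5-dimethylhepta-2,5-dien-1-yl carbonate | CC(C)(C)OC(=O)O[C@H]([Si](C)(C)c1ccccc1)/C=C(C)/C/C(C)=C\CO | intermediate
16 | tert-butyl (1R,2E,5Z)-7-bromo-1-[dimethyl(phenyl)silyl]-3,5-dimethylhepta-2,5-dien-1-yl carbonate | CC(C)(C)OC(=O)O[C@H]([Si](C)(C)c1ccccc1)/C=C(C)/C/C(C)=C\CBr | intermediate
17 | bis(pinacolboryl)methane | CC1(C)OB(CB2OC(C)(C)C(C)(C)O2)OC1(C)C | starting material
18 | lithiobis(pinacolboryl)methane (not isolated) | [Li]C(B1OC(C)(C)C(C)(C)O1)B1OC(C)(C)C(C)(C)O1 | intermediate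
19 | tert-butyl (1R,2E,5Z)-1-[dimethyl(phenyl)silyl]-3,5-dimethyl-8,8-bis(4,4,5,5-tetramethyl-1,3,2-dioxaborolan-2-yl)octa-2,5-dien-1-yl carbonate (key-step precursor) | CC(C)(C)OC(=O)O[C@H]([Si](C)(C)c1ccccc1)/C=C(C)/C/C(C)=C\CC(B1OC(C)(C)C(C)(C)O1)B1OC(C)(C)C(C)(C)O1 | intermediate
20 | 2-{(1R,6R)-6-[(E)-2-(dimethylphenylsilyl)ethenyl]-4,6-dimethylcyclohex-3-en-1-yl}-4,4,5,5-tetramethyl-1,3,2-dioxaborolane (key-step product) | CC1=CC[C@@H](B2OC(C)(C)C(C)(C)O2)[C@](C)(/C=C/[Si](C)(C)c2ccccc2)C1 | intermediate
21 | lithium [3,5-bis(trifluoromethyl)phenyl]boronate complex of 20 (not isolated) | [Li+].CC1=CC[C@@H]([B-]2(c3cc(C(F)(F)F)cc(C(F)(F)F)c3)OC(C)(C)C(C)(C)O2)[C@](C)(/C=C/[Si](C)(C)c2ccccc2)C1 | intermediate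
22 | {(E)-2-[(1S,6S)-6-bromo-1,3-dimethylcyclohex-3-en-1-yl]ethenyl}dimethyl(phenyl)silane (Br cis to the alkenyl arm) | CC1=CC[C@H](Br)[C@](C)(/C=C/[Si](C)(C)c2ccccc2)C1 | intermediate
23 | {(E)-2-[(1R,3S,4S,6S)-4-bromo-1,3-dimethyl-7-oxabicyclo[4.1.0]heptan-3-yl]ethenyl}dimethyl(phenyl)silane | C[C@@]12C[C@@](C)(/C=C/[Si](C)(C)c3ccccc3)[C@@H](Br)C[C@@H]1O2 | intermediate
24 | (1S,2S,4S,5S)-5-bromo-2-chloro-4-{(E)-2-[dimethyl(phenyl)silyl]ethenyl}-2,4-dimethylcyclohexan-1-ol | C[C@]1(Cl)C[C@@](C)(/C=C/[Si](C)(C)c2ccccc2)[C@@H](Br)C[C@@H]1O | intermediate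
25 | {(E)-2-[(1S,2S,4R,5S)-2-bromo-4,5-dichloro-1,5-dimethylcyclohexyl]ethenyl}dimethyl(phenyl)silane | C[C@]1(Cl)C[C@@](C)(/C=C/[Si](C)(C)c2ccccc2)[C@@H](Br)C[C@H]1Cl | intermediate
26 | (1S,2S,4R,5S)-2-bromo-1-[(E)-2-bromoethenyl]-4,5-dichloro-1,5-dimethylcyclohexane | C[C@]1(Cl)C[C@@](C)(/C=C/Br)[C@@H](Br)C[C@H]1Cl | target

Total step count: 17
Longest linear sequence: 17 steps (from 1 and 2 to 26)

Steps most likely to fail

Step 12 (Proposed new method). The borate may be too weak a nucleophile for the hindered, silyl-bearing π-allyl, so that β-hydride elimination to a triene or protodeboronation takes over, or the boron-bearing carbon may be delivered with poor control relative to C1. The fallback uses known reactions only and runs from enal 10 back to boronate 20. Steps 7 and 8 are repeated with the mirror-image ligand to give the (1S)-carbinol F1 and its tert-butyl carbonate F2. Copper-catalysed γ-selective allylic borylation with B2pin2 (CuOtBu, Xantphos, THF), an anti-SN2′ substitution with 1,3-chirality transfer, then gives the tertiary allylboronate F3 with the (E)-vinylsilane already in place. Lithiation–borylation with the sparteine-complexed α-lithio derivative of but-3-en-1-yl N,N-diisopropylcarbamate follows; the 1,2-metallate rearrangement proceeds with retention at the migrating tertiary carbon and inversion at the lithiated carbon, so C2 is under reagent control, and it gives the homologated secondary boronate F4. Ring-closing metathesis between the terminal vinyl group and the (Z)-trisubstituted alkene (NHC-ligated ruthenium benzylidene catalyst, CH2Cl2, 40 °C) expels allyl silyl ether and returns 20.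

Step 16. Participation of the anti-periplanar tertiary chlorine (a chloriranium ion) or E2 loss of the activated oxygen toward C3 may compete with direct displacement and erode the cis-dichloride relationship. The fallback runs from chlorohydrin 24 back to dichloride 25 and separates activation from displacement: the C4 triflate F6 is formed at −78 °C (Tf2O, 2,6-di-tert-butyl-4-methylpyridine, CH2Cl2) and displaced cold by a large excess of Bu4NCl, so that the bimolecular SN2 path is favoured over the unimolecular participation path.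

Step 13. The aryllithium may add sluggishly to the neopentylic boronate, or single-electron transfer to NBS may give a C2 radical that loses configuration. The fallback runs from boronate 20 back to bromide 22 and replaces electrophilic substitution at C–B by nucleophilic displacement at C–O: the C–B bond is oxidised with retention (NaBO3·4H2O, THF/H2O) to the alcohol F5, whose hydroxyl is trans to the alkenyl arm, and this is converted into the bromide with inversion by an Appel reaction (CBr4, PPh3, CH2Cl2).

Further compounds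
F1 | step 12 | (1S,2E,5Z)-7-[(tert-butyldimethylsilyl)oxy]-1-[dimethyl(phenyl)silyl]-3,5-dimethylhepta-2,5-dien-1-ol | O[C@@H]([Si](C)(C)c1ccccc1)/C=C(C)/C/C(C)=C\CO[Si](C)(C)C(C)(C)C
F2 | step 12 | tert-butyl (1S,2E,5Z)-7-[(tert-butyldimethylsilyl)oxy]-1-[dimethyl(phenyl)silyl]-3,5-dimethylhepta-2,5-dien-1-yl carbonate | CC(C)(C)OC(=O)O[C@@H]([Si](C)(C)c1ccccc1)/C=C(C)/C/C(C)=C\CO[Si](C)(C)C(C)(C)C
F3 | step 12 | 2-[(1E,3R,5Z)-7-[(tert-butyldimethylsilyl)oxy]-1-[dimethyl(phenyl)silyl]-3,5-dimethylhepta-1,5-dien-3-yl]-4,4,5,5-tetramethyl-1,3,2-dioxaborolane | CC1(C)OB([C@](C)(/C=C/[Si](C)(C)c2ccccc2)C/C(C)=C\CO[Si](C)(C)C(C)(C)C)OC1(C)C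
F4 | step 12 | 2-[(4R,5R,7Z)-9-[(tert-butyldimethylsilyl)oxy]-5-{(E)-2-[dimethyl(phenyl)silyl]ethenyl}-5,7-dimethylnona-1,7-dien-4-yl]-4,4,5,5-tetramethyl-1,3,2-dioxaborolane | C=CC[C@@H](B1OC(C)(C)C(C)(C)O1)[C@](C)(/C=C/[Si](C)(C)c1ccccc1)C/C(C)=C\CO[Si](C)(C)C(C)(C)C
F5 | step 13 | (1R,6S)-6-{(E)-2-[dimethyl(phenyl)silyl]ethenyl}-4,6-dimethylcyclohex-3-en-1-ol | CC1=CC[C@@H](O)[C@](C)(/C=C/[Si](C)(C)c2ccccc2)C1
F6 | step 16 | (1S,2S,4S,5S)-5-bromo-2-chloro-4-{(E)-2-[dimethyl(phenyl)silyl]ethenyl}-2,4-dimethylcyclohexyl trifluoromethanesulfonate | C[C@]1(Cl)C[C@@](C)(/C=C/[Si](C)(C)c2ccccc2)[C@@H](Br)C[C@@H]1OS(=O)(=O)C(F)(F)F
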